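**Retrosynthetic overview**
1. Key bond C17–C18 (the CH2 next to the methyl-bearing carbon of the Z-alkene): nickel-catalysed radical cross-electrophile coupling of a ring-bearing (Z)-alkenyl iodide with a primary alkyl halide that already holds the ketone and the three methyl stereocentres. The Z geometry is carried over from the iodide.
2. Keto halide: C11–C12 by hydrozirconation–acylation of (R)-6-bromo-3-methylhex-1-ene with (2R,6S)-2,6,10-trimethylundecanoyl chloride. The acid comes from NiH hydroalkylation (C8–C9) of (S)-3,7-dimethyloct-1-ene with methyl (S)-3-bromo-2-methylpropanoate.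
3. Both 3-methyl-1-alkenes: cross-metathesis to E-allyl bromides, then Cu-catalysed asymmetric SN2′ methylation.
4. Alkenyl iodide: Z-selective iodo-olefination of an aldehyde made from (R)-4-methylcyclohex-3-ene-1-carbaldehyde by acyl-radical addition to methyl acrylate, ketone methylenation and ester half-reduction.
5. Ring order: the only ring (the cyclohexene) is formed first, by an enantioselective Diels–Alder reaction of isoprene with acrolein.

Assumption: the catalyst enantiomers named in steps 1, 7 and 9 are those expected to give the stated configurations; if a measured rotation showed the opposite sense, the mirror-image catalyst would be used with no other change.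

**Step 1**
Reactants: 1 isoprene; 2 acrolein
Product: 3 (R)-4-methylcyclohex-3-ene-1-carbaldehyde
Conditions: (5S)-5-benzyl-2,2,3-trimethylimidazolidin-4-one·HCl (20 mol%), MeNO2/H2O 95:5, rt
Reagents that add atoms: none
Why: Iminium-catalysed enantioselective Diels–Alder reaction in which the benzyl group shields one face of the acrolein iminium ion, so isoprene adds para-selectively to give the (R)-aldehyde (about 90% ee) and the only ring.

**Step 2**
Reactants: 3 (R)-4-methylcyclohex-3-ene-1-carbaldehyde; 4 methyl acrylate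
Product: 5 methyl 4-[(1R)-4-methylcyclohex-3-en-1-yl]-4-oxobutanoate
Conditions: (n-Bu4N)4W10O32 (2 mol%), MeCN, 390 nm LEDs, N2, rt (3 in 1.3-fold excess)
Reagents that add atoms: none
Why: Decatungstate hydrogen-atom transfer from the formyl C–H gives a nucleophilic acyl radical that adds to the acrylate (acyl-radical Giese hydroacylation) faster than it loses CO at room temperature, and the ring stereocentre is not touched.

**Step 3**
Reactants: 5 methyl 4-[(1R)-4-methylcyclohex-3-en-1-yl]-4-oxobutanoate
Product: 6 methyl 4-[(1R)-4-methylcyclohex-3-en-1-yl]pent-4-enoate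
Conditions: Ph3PCH3Br, KOt-Bu, THF, 0 °C; then 5, −78 → 0 °C
Reagents that add atoms: methyltriphenylphosphonium bromide, C[P+](c1ccccc1)(c1ccccc1)c1ccccc1.[Br-]
Why: Wittig methylenation is selective for the ketone over the ester, and at low temperature the ylide adds faster than it enolises the ketone, so the adjacent ring stereocentre is kept.

**Step 4**
Reactants: 6 methyl 4-[(1R)-4-methylcyclohex-3-en-1-yl]pent-4-enoate
Product: 7 4-[(1R)-4-methylcyclohex-3-en-1-yl]pent-4-enal
Conditions: DIBAL-H (1.1 equiv), CH2Cl2, −78 °C; aq. Rochelle salt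
Reagents that add atoms: none
Why: Partial ester reduction with DIBAL-H stops at the aluminium hemiacetal at −78 °C and releases the aldehyde on work-up, with the alkenes inert.

**Step 5**
Reactants: 7 4-[(1R)-4-methylcyclohex-3-en-1-yl]pent-4-enal
Product: 8 (4R)-4-[(5Z)-6-iodohepta-1,5-dien-2-yl]-1-methylcyclohex-1-ene
Conditions: EtPPh3I, n-BuLi, THF, 0 °C; I2, −78 °C; NaHMDS, −20 °C; then 7, −78 → −20 °C
Reagents that add atoms: ethyltriphenylphosphonium iodide, CC[P+](c1ccccc1)(c1ccccc1)c1ccccc1.[I-]; iodine, II
Why: Stork–Zhao-type Wittig olefination with the α-iodo ylide gives the 2-iodo-2-alkene with iodine cis to the chain (Z, typically ≥10:1), which fixes the geometry of the later trisubstituted alkene.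

**Step 6**
Reactants: 9 5-bromopent-1-ene; 10 (E)-1,4-dibromobut-2-ene
Product: 11 (E)-1,6-dibromohex-2-ene
Conditions: 10 (3 equiv), Hoveyda–Grubbs II (2 mol%), CH2Cl2, 40 °C
Reagents that add atoms: none
Why: Olefin cross-metathesis of a terminal alkene with excess symmetrical dibromobutene gives the E-allyl bromide under thermodynamic control, and the alkyl bromide is inert.

**Step 7**
Reactants: 11 (E)-1,6-dibromohex-2-ene
Product: 12 (R)-6-bromo-3-methylhex-1-ene
Conditions: MeMgBr (1.2 equiv), CuBr·SMe2 (1 mol%), (R,Rp)-Taniaphos (1.2 mol%), CH2Cl2, −75 °C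
Reagents that add atoms: methylmagnesium bromide, C[Mg]Br
Why: Copper-catalysed asymmetric allylic alkylation (SN2′) delivers methyl to the γ-carbon under ligand control, setting the (R)-methyl stereocentre and the terminal vinyl group in one step while the primary alkyl bromide does not react at −75 °C.

**Step 8**
Reactants: 13 6-methylhept-1-ene; 10 (E)-1,4-dibromobut-2-ene
Product: 14 (E)-1-bromo-7-methyloct-2-ene
Conditions: 10 (3 equiv), Hoveyda–Grubbs II (2 mol%), CH2Cl2, 40 °C
Reagents that add atoms: none
Why: Olefin cross-metathesis as in step 6 gives the E-allyl bromide needed for the allylic alkylation.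

**Step 9**
Reactants: 14 (E)-1-bromo-7-methyloct-2-ene
Product: 15 (S)-3,7-dimethyloct-1-ene
Conditions: MeMgBr (1.2 equiv), CuBr·SMe2 (1 mol%), (S,Sp)-Taniaphos (1.2 mol%), CH2Cl2, −75 °C
Reagents that add atoms: methylmagnesium bromide, C[Mg]Br
Why: Copper-catalysed asymmetric allylic alkylation (SN2′) with the antipodal ligand sets the (S)-methyl stereocentre of the tail.

**Step 10**
Reactants: 15 (S)-3,7-dimethyloct-1-ene; 16 methyl (S)-3-bromo-2-methylpropanoate
Product: 18 methyl (2R,6S)-2,6,10-trimethylundecanoate, via iodo ester 17 (not isolated)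
Conditions: NiBr2·diglyme (10 mol%), 4,4′-di-tert-butyl-2,2′-bipyridine (12 mol%), (EtO)2MeSiH (2.5 equiv), Na2CO3 (2 equiv), NaI (20 mol%), DMA, rt
Reagents that add atoms: none
Why: Nickel-hydride reductive hydroalkylation in which anti-Markovnikov Ni–H insertion gives a primary alkylnickel that captures the primary radical formed from 17, so the bond forms between two CH2 carbons and the stereocentres of 15 and 16 are carried through unchanged (the descriptor at C2 changes from S to R only through CIP priorities).

**Step 11**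
Reactants: 18 methyl (2R,6S)-2,6,10-trimethylundecanoate
Product: 19 (2R,6S)-2,6,10-trimethylundecanoic acid
Conditions: LiOH·H2O (3 equiv), THF/MeOH/H2O, 0 °C → rt; 1 M HCl
Reagents that add atoms: lithium hydroxide, [Li+].[OH-]
Why: Saponification of the unhindered methyl ester under mild conditions is much faster than α-deprotonation, so C2 is not epimerised.

**Step 12**
Reactants: 19 (2R,6S)-2,6,10-trimethylundecanoic acid; 12 (R)-6-bromo-3-methylhex-1-ene
Product: 22 (4S,8R,12S)-1-bromo-4,8,12,16-tetramethylheptadecan-7-one, via acid chloride 20 (not isolated), via alkylzirconocene 21 (not isolated)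
Conditions: 19, (COCl)2, cat. DMF, CH2Cl2, 0 °C → rt, evaporate; 12, Cp2Zr(H)Cl (1.1 equiv), THF, rt; combine, CuBr·SMe2 (10 mol%), THF, 0 °C → rt
Reagents that add atoms: none
Why: Hydrozirconation with Schwartz's reagent places zirconium on the terminal carbon with the alkyl bromide tolerated, and copper-catalysed acylation of the alkylzirconocene gives the ketone under base-free conditions that leave the α-methyl stereocentre intact (C4 is S here only because bromine changes the CIP priorities).

**Step 13**
Reactants: 8 (4R)-4-[(5Z)-6-iodohepta-1,5-dien-2-yl]-1-methylcyclohex-1-ene; 22 (4S,8R,12S)-1-bromo-4,8,12,16-tetramethylheptadecan-7-one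
Product: 24 (6S,10R,14R,18Z)-2,6,10,14,18-pentamethyl-22-[(1R)-4-methylcyclohex-3-en-1-yl]tricosa-18,22-dien-11-one (target CNP0272027.1), via keto iodide 23 (not isolated)
Conditions: 22 (1.5 equiv), NaI (2 equiv), DMA, 40 °C, 1 h; then 8 (1 equiv), NiBr2·glyme (10 mol%), 4,4′-di-tert-butyl-2,2′-bipyridine (10 mol%), Zn dust (2 equiv), DMA, 25 → 40 °C
Reagents that add atoms: none
Why: Nickel-catalysed cross-electrophile (reductive) coupling in which the alkenyl iodide adds to Ni(0) with retention, the primary alkyl radical from 23 (halogen-atom abstraction by nickel) is captured at nickel and reductive elimination forms C17–C18 with the Z geometry of 8, under neutral conditions that tolerate the epimerisable ketone and the other alkenes.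

**Compound list**
1 | isoprene | C=CC(C)=C | starting material
2 | acrolein | C=CC=O | starting material
3 | (R)-4-methylcyclohex-3-ene-1-carbaldehyde | O=C[C@H]1CC=C(C)CC1 | intermediate
4 | methyl acrylate | C=CC(=O)OC | starting material
5 | methyl 4-[(1R)-4-methylcyclohex-3-en-1-yl]-4-oxobutanoate | COC(=O)CCC(=O)[C@H]1CC=C(C)CC1 | intermediate
6 | methyl 4-[(1R)-4-methylcyclohex-3-en-1-yl]pent-4-enoate | COC(=O)CCC(=C)[C@H]1CC=C(C)CC1 | intermediate
7 | 4-[(1R)-4-methylcyclohex-3-en-1-yl]pent-4-enal | O=CCCC(=C)[C@H]1CC=C(C)CC1 | intermediate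
8 | (4R)-4-[(5Z)-6-iodohepta-1,5-dien-2-yl]-1-methylcyclohex-1-ene | C=C(CC/C=C(/C)I)[C@H]1CC=C(C)CC1 | intermediate
9 | 5-bromopent-1-ene | C=CCCCBr | starting material
10 | (E)-1,4-dibromobut-2-ene | BrC/C=C/CBr | starting material
11 | (E)-1,6-dibromohex-2-ene | BrC/C=C/CCCBr | intermediate
12 | (R)-6-bromo-3-methylhex-1-ene | C=C[C@H](C)CCCBr | intermediate
13 | 6-methylhept-1-ene | C=CCCCC(C)C | starting material
14 | (E)-1-bromo-7-methyloct-2-ene | BrC/C=C/CCCC(C)C | intermediate
15 | (S)-3,7-dimethyloct-1-ene | C=C[C@@H](C)CCCC(C)C | intermediate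
16 | methyl (S)-3-bromo-2-methylpropanoate | COC(=O)[C@H](C)CBr | starting material
17 | methyl (S)-3-iodo-2-methylpropanoate | COC(=O)[C@H](C)CI | intermediate
18 | methyl (2R,6S)-2,6,10-trimethylundecanoate | COC(=O)[C@H](C)CCC[C@@H](C)CCCC(C)C | intermediate
19 | (2R,6S)-2,6,10-trimethylundecanoic acid | OC(=O)[C@H](C)CCC[C@@H](C)CCCC(C)C | intermediate
20 | (2R,6S)-2,6,10-trimethylundecanoyl chloride | ClC(=O)[C@H](C)CCC[C@@H](C)CCCC(C)C | intermediate
21 | [(3R)-6-bromo-3-methylhexyl]chloridobis(cyclopentadienyl)zirconium (Cp rings written σ-bonded) | Cl[Zr](CC[C@H](C)CCCBr)(C1C=CC=C1)C1C=CC=C1 | intermediate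
22 | (4S,8R,12S)-1-bromo-4,8,12,16-tetramethylheptadecan-7-one | BrCCC[C@@H](C)CCC(=O)[C@H](C)CCC[C@@H](C)CCCC(C)C | intermediate
23 | (4S,8R,12S)-1-iodo-4,8,12,16-tetramethylheptadecan-7-one | ICCC[C@@H](C)CCC(=O)[C@H](C)CCC[C@@H](C)CCCC(C)C | intermediate
24 | (6S,10R,14R,18Z)-2,6,10,14,18-pentamethyl-22-[(1R)-4-methylcyclohex-3-en-1-yl]tricosa-18,22-dien-11-one | C=C(CC/C=C(/C)CCC[C@@H](C)CCC(=O)[C@H](C)CCC[C@@H](C)CCCC(C)C)[C@H]1CC=C(C)CC1 | target

**Step count and risk**
Total steps: 13. Longest linear sequence: 6 (steps 8 → 9 → 10 → 11 → 12 → 13; the head branch, steps 1–5 then 13, is equally long).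

The three steps most likely to fail:

Step 13 (key coupling). The risks are homodimerisation of the hindered alkenyl iodide, simple reduction of either partner, and some loss of Z purity. The fallback sets out from 8 and comes back at 24. Compound 8 is treated with t-BuLi (2.1 equiv, Et2O, −78 °C) and then ZnCl2 to give, with retention, chloro{(2Z)-6-[(1R)-4-methylcyclohex-3-en-1-yl]hepta-2,6-dien-2-yl}zinc F6. Iodide 23 is made from 22 with NaI in acetone and isolated. F6 and 23 are then joined with NiCl2·glyme/2,2′-bipyridine in THF/DMA at room temperature to give 24. The alkyl iodide is still opened to the primary radical at nickel, but the alkenyl partner enters as a preformed nucleophile, which removes the alkenyl homocoupling pathway.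

Step 10 (NiH hydroalkylation). The risks are base-induced loss of HX from the β-halo ester to methyl methacrylate, hydrodehalogenation, and Ni–H chain walking near the C3 stereocentre of 15. The fallback sets out from 15 and 16 and comes back at 18. Compound 15 is hydrozirconated (Cp2Zr(H)Cl, THF) and quenched with NBS to give (S)-1-bromo-3,7-dimethyloctane F4. Compound 16 is converted with iodine-activated zinc dust in DMA into bromo[(2S)-3-methoxy-2-methyl-3-oxopropyl]zinc F5. F4 and F5 are then joined in a nickel/Pybox-catalysed alkyl–alkyl Negishi coupling (Ni(cod)2, s-Bu-Pybox, DMA, rt) to give 18.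

Step 2 (photochemical hydroacylation). The risks are decarbonylation of the secondary acyl radical and competing abstraction of allylic hydrogens. The fallback sets out from 3 and comes back at 7, so steps 3 and 4 are not needed, at the cost of one extra step. Compound 3 is treated with the Grignard reagent of 2-(2-bromoethyl)-1,3-dioxolane (THF, 0 °C) to give 3-(1,3-dioxolan-2-yl)-1-[(1R)-4-methylcyclohex-3-en-1-yl]propan-1-ol F1 as a mixture of carbinol epimers. Dess–Martin oxidation gives 3-(1,3-dioxolan-2-yl)-1-[(1R)-4-methylcyclohex-3-en-1-yl]propan-1-one F2. Wittig methylenation (Ph3P=CH2, THF) gives 2-{3-[(1R)-4-methylcyclohex-3-en-1-yl]but-3-en-1-yl}-1,3-dioxolane F3, and aqueous HCl in THF releases 7.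

**Further compounds**
F1 | step 2 | 3-(1,3-dioxolan-2-yl)-1-[(1R)-4-methylcyclohex-3-en-1-yl]propan-1-ol | OC(CCC1OCCO1)[C@H]1CC=C(C)CC1
F2 | step 2 | 3-(1,3-dioxolan-2-yl)-1-[(1R)-4-methylcyclohex-3-en-1-yl]propan-1-one | O=C(CCC1OCCO1)[C@H]1CC=C(C)CC1
F3 | step 2 | 2-{3-[(1R)-4-methylcyclohex-3-en-1-yl]but-3-en-1-yl}-1,3-dioxolane | C=C(CCC1OCCO1)[C@H]1CC=C(C)CC1
F4 | step 10 | (S)-1-bromo-3,7-dimethyloctane | BrCC[C@@H](C)CCCC(C)C
F5 | step 10 | bromo[(2S)-3-methoxy-2-methyl-3-oxopropyl]zinc | COC(=O)[C@H](C)C[Zn]Br
F6 | step 13 | chloro{(2Z)-6-[(1R)-4-methylcyclohex-3-en-1-yl]hepta-2,6-dien-2-yl}zinc | C=C(CC/C=C(/C)[Zn]Cl)[C@H]1CC=C(C)CC1
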